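**Plan**
- Retrosynthetic cuts, in order: C8=C17 (methylenation of a parked C8 ketone), the two aryl C–Br bonds, C3–Br (from the C3 ketone via a bromoalkene), C4–C1' (enolate alkylation with the halogenated side chain), the C1–C2 saturation, then C9–C10, which opens ring B to a meta-tethered 2,4-dimethylphenol bearing a Z allylic carbonate; the tether is cut at C5–C6, C9–C11 and C7–C8.
- Enabling feature: in ring A, C10 (angular methyl) is para to C3 and C4 (methyl) is ortho to it, so ring A can be carried as a 2,4-dimethylphenol; C9 (arylmethyl), C8 and the exocyclic C17 form an allyl unit that the para carbon C10 can attack at C9.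
- Forward: ring A is bought as an arene; the chain is built by carbomagnesiation, Negishi and Suzuki couplings; ring B closes in the dearomatisation; the side chain is joined at C4 by Birch reduction–alkylation; C3–Br, aryl bromination and the C8 methylene come last.
- Stereochemistry: C9/C10 from the chiral iridium catalyst and a chair closure; C5/C4 from the reductive alkylation (trans fusion, entry anti to the C10 methyl); C3 from hydrogen-atom-transfer hydrogenation (equatorial Br); C3' from a catalytic enantioselective bromochlorination of prenol.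

Key step: step 12

Remark: atoms are numbered labdane-style (ring A = C1–C5 and C10, ring B = C5–C10, C17 = exocyclic methylene carbon, C11 = benzylic CH2, C1'–C4' = side chain on C4); R/S descriptors refer to this numbering unless a full name is given.
Assumption on the chemistry: the sense of induction of the chiral ligands in steps 12 and 14 cannot be read from a close analogue, so in step 12 it is not assigned in advance of a trial run, and in step 14 the ligand antipode is taken if a first run gives the opposite series.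

**Step 1**
Reactants: 1 2-bromo-1,3-dimethylbenzene
Product: 2 2-bromo-1,3-dimethyl-4-nitrobenzene
Conditions: HNO3 (65%), H2SO4, 0 °C
Reagents that add atoms: nitric acid, O[N+](=O)[O-]
Why: Electrophilic aromatic nitration should go to C4, which is ortho to one methyl group and para to the other, whereas the position para to bromine is meta to both.

**Step 2**
Reactants: 2 2-bromo-1,3-dimethyl-4-nitrobenzene
Product: 3 3-bromo-2,4-dimethylaniline
Conditions: H2 (1 atm), 5% Pt/C (sulfided), EtOAc, rt
Reagents that add atoms: none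
Why: Catalytic hydrogenation over sulfided platinum reduces the nitro group and should leave the aryl bromide intact.

**Step 3**
Reactants: 3 3-bromo-2,4-dimethylaniline
Product: 5 3-bromo-2,4-dimethylphenol, via diazonium salt 4 (not isolated)
Conditions: NaNO2, H2SO4 (aq), 0 °C; then H2SO4 (aq), 100 °C
Reagents that add atoms: water, O
Why: Diazotisation and thermal hydrolysis of the arenediazonium salt replace NH2 by OH without touching the flanked bromide.

**Step 4**
Reactants: 5 3-bromo-2,4-dimethylphenol
Product: 6 (3-bromo-2,4-dimethylphenoxy)triisopropylsilane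
Conditions: TIPSCl, imidazole, DMF, rt
Reagents that add atoms: chlorotriisopropylsilane, CC(C)[Si](Cl)(C(C)C)C(C)C
Why: Silylation gives an aryl silyl ether that should survive the basic cross-coupling and can later be removed by fluoride beside the MOM ether.

**Step 5**
Reactants: 7 2-(hydroxymethyl)phenol
Product: 8 [2-(methoxymethoxy)phenyl]methanol
Conditions: MOMCl, K2CO3, acetone, 0 °C → rt
Reagents that add atoms: chloromethyl methyl ether, COCCl
Why: Williamson-type O-alkylation is selective for the phenoxide, because carbonate does not deprotonate the benzylic alcohol.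

**Step 6**
Reactants: 8 [2-(methoxymethoxy)phenyl]methanol
Product: 9 1-(chloromethyl)-2-(methoxymethoxy)benzene
Conditions: PPh3, NCS, CH2Cl2, 0 °C
Reagents that add atoms: N-chlorosuccinimide, O=C1CCC(=O)N1Cl
Why: Appel-type chlorination converts the benzylic alcohol to the chloride under neutral conditions that spare the acetal.

**Step 7**
Reactants: 10 prop-2-yn-1-ol
Product: 12 (2Z)-2-ethenyl-3-iodoprop-2-en-1-ol, via alkenylmagnesium alkoxide 11 (not isolated)
Conditions: CH2=CHMgBr (3 equiv), CuI (10 mol%), THF, −10 °C → rt; then I2, −78 → 0 °C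
Reagents that add atoms: vinylmagnesium bromide, C=C[Mg]Br; iodine, II
Why: Copper-catalysed anti-carbomagnesiation of the propargylic alkoxide puts the vinyl group on C2 and magnesium on C3 in a five-membered chelate, so iodinolysis with retention should place iodine cis to CH2OH (Z).

**Step 8**
Reactants: 12 (2Z)-2-ethenyl-3-iodoprop-2-en-1-ol; 9 1-(chloromethyl)-2-(methoxymethoxy)benzene
Product: 14 (2Z)-2-ethenyl-4-[2-(methoxymethoxy)phenyl]but-2-en-1-ol, via benzylzinc chloride 13 (not isolated)
Conditions: 9, Zn dust, LiCl, THF, rt; then 12, Pd(OAc)2 (2 mol%), SPhos (4 mol%), THF, rt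
Reagents that add atoms: none
Why: Negishi coupling of an alkenyl iodide with a benzylic zinc halide keeps the alkene geometry and tolerates the free hydroxyl group, so the arylmethyl group ends up cis to CH2OH.

**Step 9**
Reactants: 14 (2Z)-2-ethenyl-4-[2-(methoxymethoxy)phenyl]but-2-en-1-ol; 6 (3-bromo-2,4-dimethylphenoxy)triisopropylsilane
Product: 16 (2Z)-2-{2-[2,6-dimethyl-3-(triisopropylsilyloxy)phenyl]ethyl}-4-[2-(methoxymethoxy)phenyl]but-2-en-1-ol, via bis-borane 15 (not isolated)
Conditions: 9-BBN-H (2.2 equiv), THF, 0 °C → rt; then 6, Pd(OAc)2 (5 mol%), SPhos (10 mol%), K3PO4 (aq), THF, 60 °C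
Reagents that add atoms: none
Why: 9-BBN hydroborates only the terminal vinyl group of the diene at its CH2 end (the hydroxyl is held as a borinate), and B-alkyl Suzuki–Miyaura coupling with a biarylphosphine ligand joins the primary alkylborane to the di-ortho-substituted aryl bromide.

**Step 10**
Reactants: 16 (the Z allylic alcohol above)
Product: 17 (2Z)-2-{2-[2,6-dimethyl-3-(triisopropylsilyloxy)phenyl]ethyl}-4-[2-(methoxymethoxy)phenyl]but-2-en-1-yl methyl carbonate
Conditions: ClCO2Me, pyridine, CH2Cl2, 0 °C
Reagents that add atoms: methyl chloroformate, COC(=O)Cl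
Why: Acylation of the primary allylic alcohol installs the carbonate leaving group needed for ionisation.

**Step 11**
Reactants: 17 (the silyl-protected carbonate above)
Product: 18 (2Z)-2-[2-(3-hydroxy-2,6-dimethylphenyl)ethyl]-4-[2-(methoxymethoxy)phenyl]but-2-en-1-yl methyl carbonate
Conditions: TBAF, AcOH (1:1), THF, 0 °C
Reagents that add atoms: none
Why: Buffered fluoride cleaves the aryl silyl ether quickly and should leave the allylic carbonate and the MOM ether intact.

**Step 12**
Reactants: 18 (the Z phenol carbonate above)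
Product: 19 (4aS,5R)-5-{[2-(methoxymethoxy)phenyl]methyl}-1,4a-dimethyl-6-methylidene-5,6,7,8-tetrahydronaphthalen-2(4aH)-one [(9R,10S) dienone]
Conditions: [Ir(cod)Cl]2 (4 mol%), BINOL-derived N,N-bis(1-phenylethyl)phosphoramidite (8 mol%; all-like diastereomer, whichever enantiomer leads to the 9R,10S series), n-PrNH2 pre-activation, Cs2CO3 (0.2 equiv), THF (0.02 M), 50 °C
Reagents that add atoms: none
Why: Proposed new method: the cyclometalated monovalent iridium phosphoramidite complex ionises the allylic carbonate to a trivalent iridium allyl complex (C17–C8–C9), and the phenolate, freed by the methoxide released on decarboxylation, attacks through its para carbon C10 at the substituted terminus C9 anti to the metal; the C10 methyl group blocks rearomatisation, so the cross-conjugated dienone results. The closest known reaction type is the [Ir(cod)Cl]2/phosphoramidite-catalysed intramolecular asymmetric allylic dearomatisation of phenols, established for allyl units without a substituent on the central carbon; the 2-alkyl, Z-configured allyl unit used here is untested. Ring B closes in a 6-exo mode (C9–C10 bond formed, C8=C17 left outside the ring) through a chair in which the phenolate and allyl planes are stacked and C5 and C8 are staggered. C9 is set by the ligand, which decides the allyl face that iridium occupies; C10 follows from the chair, because the Z geometry holds the arylmethyl group cis to C17 and so places it equatorial on ring B, cis to the C10 methyl group. The step needs para (C10) over ortho (C4) attack and the substituted over the unsubstituted terminus. The para carbon has the larger phenolate coefficient, lies away from the cation-bearing oxygen and leads to the more stable dienone, and iridium allyl complexes are normally attacked at the more substituted terminus.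

**Step 13**
Reactants: 19 (9R,10S) dienone
Product: 20 (4aS,5R)-5-{[2-(methoxymethoxy)phenyl]methyl}-1,4a-dimethyl-6-methylidene-4,4a,5,6,7,8-hexahydronaphthalen-2(3H)-one [(9R,10S) enone]
Conditions: [(Ph3P)CuH]6 (5 mol%), PhMe2SiH (1.5 equiv), t-BuOH (1.5 equiv), toluene, rt
Reagents that add atoms: none
Why: Copper hydride conjugate reduction delivers hydride only to C1 of the disubstituted enone arm, since the C4=C5 arm is fully substituted at its β-carbon, and it leaves the isolated exocyclic alkene alone.

**Step 14**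
Reactants: 21 3-methylbut-2-en-1-ol
Product: 22 (2R)-2-bromo-3-chloro-3-methylbutan-1-ol
Conditions: NBS (1.1 equiv), ClTi(OiPr)3 (1.1 equiv), chiral tridentate amino-alcohol salicylaldimine (Schiff-base) ligand (20 mol%), hexanes, −20 °C
Reagents that add atoms: N-bromosuccinimide, O=C1CCC(=O)N1Br; chlorotitanium triisopropoxide, CC(C)O[Ti](Cl)(OC(C)C)OC(C)C
Why: Titanium-mediated catalytic enantioselective bromochlorination of an allylic alcohol adds Br and Cl anti across the alkene with chloride at the tertiary carbon, and the chiral ligand sets the CHBr centre.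

**Step 15**
Reactants: 22 (2R)-2-bromo-3-chloro-3-methylbutan-1-ol
Product: 23 (2R)-2-bromo-3-chloro-3-methylbutyl trifluoromethanesulfonate
Conditions: Tf2O, 2,6-lutidine, CH2Cl2, −78 °C
Reagents that add atoms: trifluoromethanesulfonic anhydride, O=S(=O)(OS(=O)(=O)C(F)(F)F)C(F)(F)F
Why: Sulfonylation at low temperature activates the primary carbon for substitution without touching the CHBr centre.

**Step 16**
Reactants: 23 (2R)-2-bromo-3-chloro-3-methylbutyl trifluoromethanesulfonate
Product: 24 (4R)-4-bromo-5-chloro-5-methylhex-1-ene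
Conditions: CH2=CHMgBr (1.5 equiv), CuBr·SMe2 (10 mol%), THF, −78 → −30 °C
Reagents that add atoms: vinylmagnesium bromide, C=C[Mg]Br
Why: Copper-catalysed coupling of a primary alkyl triflate with a vinyl Grignard reagent substitutes at the CH2 carbon, which is far more reactive than the hindered secondary bromide and the tertiary chloride.

**Step 17**
Reactants: 24 (4R)-4-bromo-5-chloro-5-methylhex-1-ene
Product: 26 (3R)-3-bromo-4-chloro-4-methylpentan-1-ol, via ozonide 25 (not isolated)
Conditions: O3, CH2Cl2, −78 °C; then NaBH4, MeOH, −78 → 0 °C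
Reagents that add atoms: ozone, [O-][O+]=O
Why: Ozonolysis with borohydride work-up gives the primary alcohol directly, so the elimination-prone β-bromo aldehyde is never handled.

**Step 18**
Reactants: 26 (3R)-3-bromo-4-chloro-4-methylpentan-1-ol
Product: 27 (3R)-3-bromo-4-chloro-1-iodo-4-methylpentane
Conditions: I2, PPh3, imidazole, CH2Cl2, 0 °C
Reagents that add atoms: iodine, II
Why: Appel-type iodination acts only at the primary carbinol carbon.

**Step 19**
Reactants: 20 (9R,10S) enone; 27 (3R)-3-bromo-4-chloro-1-iodo-4-methylpentane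
Product: 29 (4R,5S,9R,10S)-4-[(3R)-3-bromo-4-chloro-4-methylpentyl]-9-[2-(methoxymethoxy)benzyl]-4,10-dimethyl-8-methylidene-trans-decalin-3-one, via lithium enolate 28 (not isolated)
Conditions: Li (2.2 equiv), NH3(l)/THF, t-BuOH (1.0 equiv), −78 °C; isoprene; NH3 evaporated; 27 (3 equiv), THF–HMPA, −40 °C → rt
Reagents that add atoms: none
Why: Birch-type reductive alkylation: electron transfer and axial protonation at C5 give the trans-fused C3–C4 lithium enolate regiospecifically, and the iodide should enter at C4 on the face away from the axial C10 methyl group, leaving the C4 methyl axial and syn to it.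

**Step 20**
Reactants: 29 (the C3 ketone above)
Product: 30 (E)-hydrazone of 29 at C3
Conditions: N2H4·H2O, Et3N, EtOH, 70 °C
Reagents that add atoms: hydrazine, NN
Why: Condensation with the only ketone gives the hydrazone; the neopentyl-type secondary bromide and the β-bromo tertiary chloride are poor substitution substrates and should survive.

**Step 21**
Reactants: 30 (the hydrazone above)
Product: 31 (4R,5S,9R,10S)-3-bromo-4-[(3R)-3-bromo-4-chloro-4-methylpentyl]-9-[2-(methoxymethoxy)benzyl]-4,10-dimethyl-8-methylidene-trans-decal-2-ene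
Conditions: NBS (2.2 equiv), pyridine, CH2Cl2, 0 °C
Reagents that add atoms: N-bromosuccinimide, O=C1CCC(=O)N1Br
Why: Barton vinyl halide synthesis in its N-bromosuccinimide form: oxidation to the diazo compound, bromination, loss of N2 and proton loss from C2 (C4 is quaternary) give the 3-bromo-2-ene, and the hydrazone reacts much faster than the isolated alkene.

**Step 22**
Reactants: 31 (the bromoalkene above)
Product: 33 (4R,5S,9S,10R)-3-bromo-4-[(3R)-3-bromo-4-chloro-4-methylpentyl]-9-[2-(methoxymethoxy)benzyl]-4,10-dimethyl-trans-decal-2-en-8-one, via diol 32 (not isolated)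
Conditions: OsO4 (2 mol%), NaIO4 (4 equiv), 2,6-lutidine, dioxane/H2O, rt
Reagents that add atoms: osmium tetroxide (catalytic oxygen carrier), O=[Os](=O)(=O)=O; sodium periodate (terminal oxidant), [Na+].[O-][I](=O)(=O)=O
Why: Lemieux–Johnson oxidation cleaves the electron-rich 1,1-disubstituted alkene in preference to the electron-poor bromoalkene, and the C9 arylmethyl group stays in (or epimerises to) its equatorial, thermodynamically preferred position beside the new ketone.

**Step 23**
Reactants: 33 (the bromoalkene ketone above)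
Product: 34 (3R,4R,5S,9S,10R)-3-bromo-4-[(3R)-3-bromo-4-chloro-4-methylpentyl]-9-[2-(methoxymethoxy)benzyl]-4,10-dimethyl-trans-decalin-8-one
Conditions: Mn(dpm)3 (10 mol%), PhSiH3, TBHP, i-PrOH, rt
Reagents that add atoms: none
Why: Manganese-catalysed hydrogen-atom-transfer (Mukaiyama-type) hydrogenation, known for haloalkenes, adds a hydrogen atom to C2 and then delivers hydrogen to the C3 α-bromo radical on the face away from the axial C4 and C10 methyl groups, which should give the equatorial bromide without cleaving C–Br bonds.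

**Step 24**
Reactants: 34 (the MOM-protected bromo ketone above)
Product: 35 (3R,4R,5S,9S,10R)-3-bromo-4-[(3R)-3-bromo-4-chloro-4-methylpentyl]-9-(2-hydroxybenzyl)-4,10-dimethyl-trans-decalin-8-one
Conditions: 2 M HCl (aq), THF, 40 °C
Reagents that add atoms: none
Why: Acid hydrolysis of the methoxymethyl acetal frees the phenol, and the alkyl halides and the ketone are stable to dilute aqueous acid.

**Step 25**
Reactants: 35 (the phenol ketone above)
Product: 36 (3R,4R,5S,9S,10R)-3-bromo-4-[(3R)-3-bromo-4-chloro-4-methylpentyl]-9-(3,5-dibromo-2-hydroxybenzyl)-4,10-dimethyl-trans-decalin-8-one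
Conditions: NBS (2.05 equiv), MeCN, 0 °C, dark
Reagents that add atoms: N-bromosuccinimide, O=C1CCC(=O)N1Br
Why: Electrophilic aromatic bromination of the free phenol occurs at the open para and ortho positions, and since no alkene is present at this stage bromoetherification cannot compete.

**Step 26**
Reactants: 36 (the dibromophenol ketone above)
Product: 39 2,4-dibromo-6-{[(1R,4aS,5R,6R,8aS)-6-bromo-5-[(3R)-3-bromo-4-chloro-4-methylpentyl]-5,8a-dimethyl-2-methylidenedecahydronaphthalen-1-yl]methyl}phenol (CNP0318265.2), via keto silyl ether 37 (not isolated), via methylidene silyl ether 38 (not isolated)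
Conditions: TMSCl, Et3N, CH2Cl2, 0 °C; then Cp2TiMe2 (3 equiv), toluene, 70 °C, dark; then 1 M HCl (aq), THF, rt
Reagents that add atoms: dimethyltitanocene, C[Ti](C)(C1C=CC=C1)C1C=CC=C1
Why: Petasis methylenation through Cp2Ti=CH2 is non-basic and so should spare the alkyl bromides, the tertiary chloride and C9, while transient silylation stops the phenol from consuming the reagent or forming a hemiketal with the C8 ketone.

**Compound list**
1 | 2-bromo-1,3-dimethylbenzene | Cc1cccc(C)c1Br | starting material
2 | 2-bromo-1,3-dimethyl-4-nitrobenzene | Cc1ccc([N+](=O)[O-])c(C)c1Br | intermediate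
3 | 3-bromo-2,4-dimethylaniline | Cc1ccc(N)c(C)c1Br | intermediate
4 | 3-bromo-2,4-dimethylbenzenediazonium hydrogensulfate | Cc1ccc([N+]#N)c(C)c1Br.OS(=O)(=O)[O-] | intermediate
5 | 3-bromo-2,4-dimethylphenol | Cc1ccc(O)c(C)c1Br | intermediate
6 | (3-bromo-2,4-dimethylphenoxy)triisopropylsilane | Cc1ccc(O[Si](C(C)C)(C(C)C)C(C)C)c(C)c1Br | intermediate
7 | 2-(hydroxymethyl)phenol | OCc1ccccc1O | starting material
8 | [2-(methoxymethoxy)phenyl]methanol | OCc1ccccc1OCOC | intermediate
9 | 1-(chloromethyl)-2-(methoxymethoxy)benzene | ClCc1ccccc1OCOC | intermediate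
10 | prop-2-yn-1-ol | C#CCO | starting material
11 | bromomagnesium (2Z)-3-(bromomagnesio)-2-ethenylprop-2-en-1-olate | Br[Mg]OC/C(C=C)=C\[Mg]Br | intermediate
12 | (2Z)-2-ethenyl-3-iodoprop-2-en-1-ol | OC/C(C=C)=C\I | intermediate
13 | [2-(methoxymethoxy)benzyl]zinc chloride | Cl[Zn]Cc1ccccc1OCOC | intermediate
14 | (2Z)-2-ethenyl-4-[2-(methoxymethoxy)phenyl]but-2-en-1-ol | OC/C(C=C)=C\Cc1ccccc1OCOC | intermediate
15 | bis(9-BBN) adduct of 14 (O-borinate and terminal C-borane, Z alkene) | C1CCC2CCCC1B2OC/C(CCB1C2CCCC1CCC2)=C\Cc1ccccc1OCOC | intermediate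
16 | (2Z)-2-{2-[2,6-dimethyl-3-(triisopropylsilyloxy)phenyl]ethyl}-4-[2-(methoxymethoxy)phenyl]but-2-en-1-ol | OC/C(CCc1c(C)ccc(O[Si](C(C)C)(C(C)C)C(C)C)c1C)=C\Cc1ccccc1OCOC | intermediate
17 | (2Z)-2-{2-[2,6-dimethyl-3-(triisopropylsilyloxy)phenyl]ethyl}-4-[2-(methoxymethoxy)phenyl]but-2-en-1-yl methyl carbonate | COC(=O)OC/C(CCc1c(C)ccc(O[Si](C(C)C)(C(C)C)C(C)C)c1C)=C\Cc1ccccc1OCOC | intermediate
18 | (2Z)-2-[2-(3-hydroxy-2,6-dimethylphenyl)ethyl]-4-[2-(methoxymethoxy)phenyl]but-2-en-1-yl methyl carbonate | COC(=O)OC/C(CCc1c(C)ccc(O)c1C)=C\Cc1ccccc1OCOC | intermediate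
19 | (4aS,5R)-5-{[2-(methoxymethoxy)phenyl]methyl}-1,4a-dimethyl-6-methylidene-5,6,7,8-tetrahydronaphthalen-2(4aH)-one | C=C1CCC2=C(C)C(=O)C=C[C@@]2(C)[C@@H]1Cc1ccccc1OCOC | intermediate
20 | (4aS,5R)-5-{[2-(methoxymethoxy)phenyl]methyl}-1,4a-dimethyl-6-methylidene-4,4a,5,6,7,8-hexahydronaphthalen-2(3H)-one | C=C1CCC2=C(C)C(=O)CC[C@@]2(C)[C@@H]1Cc1ccccc1OCOC | intermediate
21 | 3-methylbut-2-en-1-ol | CC(C)=CCO | starting material
22 | (2R)-2-bromo-3-chloro-3-methylbutan-1-ol | OC[C@@H](Br)C(C)(C)Cl | intermediate
23 | (2R)-2-bromo-3-chloro-3-methylbutyl trifluoromethanesulfonate | O=S(=O)(OC[C@@H](Br)C(C)(C)Cl)C(F)(F)F | intermediate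
24 | (4R)-4-bromo-5-chloro-5-methylhex-1-ene | C=CC[C@@H](Br)C(C)(C)Cl | intermediate
25 | 3-[(2R)-2-bromo-3-chloro-3-methylbutyl]-1,2,4-trioxolane (ozonide, ring carbon unassigned) | C1OC(C[C@@H](Br)C(C)(C)Cl)OO1 | intermediate
26 | (3R)-3-bromo-4-chloro-4-methylpentan-1-ol | OCC[C@@H](Br)C(C)(C)Cl | intermediate
27 | (3R)-3-bromo-4-chloro-1-iodo-4-methylpentane | ICC[C@@H](Br)C(C)(C)Cl | intermediate
28 | lithium (5S,9R,10S) C3–C4 enolate of the trans-fused ketone | C=C1CC[C@@H]2C(C)=C(O[Li])CC[C@@]2(C)[C@@H]1Cc1ccccc1OCOC | intermediate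
29 | (4R,5S,9R,10S)-4-[(3R)-3-bromo-4-chloro-4-methylpentyl]-9-[2-(methoxymethoxy)benzyl]-4,10-dimethyl-8-methylidene-trans-decalin-3-one | C=C1CC[C@@H]2[C@@](C)(CC[C@@H](Br)C(C)(C)Cl)C(=O)CC[C@@]2(C)[C@@H]1Cc1ccccc1OCOC | intermediate
30 | (E)-hydrazone of 29 at C3 | C=C1CC[C@@H]2[C@@](C)(CC[C@@H](Br)C(C)(C)Cl)/C(=N/N)CC[C@@]2(C)[C@@H]1Cc1ccccc1OCOC | intermediate
31 | (4R,5S,9R,10S)-3-bromo-2-ene (bromoalkene, C8 methylidene) | C=C1CC[C@@H]2[C@@](C)(CC[C@@H](Br)C(C)(C)Cl)C(Br)=CC[C@@]2(C)[C@@H]1Cc1ccccc1OCOC | intermediate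
32 | 8,17-diol of 31 (C8 hydroxyl equatorial) | OC[C@]1(O)CC[C@@H]2[C@@](C)(CC[C@@H](Br)C(C)(C)Cl)C(Br)=CC[C@@]2(C)[C@@H]1Cc1ccccc1OCOC | intermediate
33 | (4R,5S,9S,10R)-3-bromo-2-en-8-one | O=C1CC[C@@H]2[C@@](C)(CC[C@@H](Br)C(C)(C)Cl)C(Br)=CC[C@@]2(C)[C@@H]1Cc1ccccc1OCOC | intermediate
34 | (3R,4R,5S,9S,10R)-3-bromo-8-one, MOM ether | O=C1CC[C@@H]2[C@@](C)(CC[C@@H](Br)C(C)(C)Cl)[C@H](Br)CC[C@@]2(C)[C@@H]1Cc1ccccc1OCOC | intermediate
35 | (3R,4R,5S,9S,10R)-3-bromo-8-one, free phenol | O=C1CC[C@@H]2[C@@](C)(CC[C@@H](Br)C(C)(C)Cl)[C@H](Br)CC[C@@]2(C)[C@@H]1Cc1ccccc1O | intermediate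
36 | (3R,4R,5S,9S,10R)-3-bromo-9-(3,5-dibromo-2-hydroxybenzyl)-8-one | O=C1CC[C@@H]2[C@@](C)(CC[C@@H](Br)C(C)(C)Cl)[C@H](Br)CC[C@@]2(C)[C@@H]1Cc1cc(Br)cc(Br)c1O | intermediate
37 | trimethylsilyl ether of 36 | O=C1CC[C@@H]2[C@@](C)(CC[C@@H](Br)C(C)(C)Cl)[C@H](Br)CC[C@@]2(C)[C@@H]1Cc1cc(Br)cc(Br)c1O[Si](C)(C)C | intermediate
38 | trimethylsilyl ether of 39 | C=C1CC[C@@H]2[C@@](C)(CC[C@@H](Br)C(C)(C)Cl)[C@H](Br)CC[C@@]2(C)[C@@H]1Cc1cc(Br)cc(Br)c1O[Si](C)(C)C | intermediate
39 | 2,4-dibromo-6-{[(1R,4aS,5R,6R,8aS)-6-bromo-5-[(3R)-3-bromo-4-chloro-4-methylpentyl]-5,8a-dimethyl-2-methylidenedecahydronaphthalen-1-yl]methyl}phenol | C=C1CC[C@@H]2[C@@](C)(CC[C@@H](Br)C(C)(C)Cl)[C@H](Br)CC[C@@]2(C)[C@@H]1Cc1cc(Br)cc(Br)c1O | target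

**Count**
Total steps: 26. Longest linear sequence: 17 steps (1–4, 9–13, 19–26) from 2-bromo-1,3-dimethylbenzene.

**Steps most likely to fail**

1. Step 12 (proposed new method). The 2-substituted carbonate may not ionise, attack may occur at the unsubstituted terminus C17 or through the ortho carbon C4, or closure may run through a boat and invert C9 relative to C10. A wrong C9 alone would be repaired later, because C9 can epimerise to the equatorial position at the C8 ketone stage (steps 22–25); a wrong C10 would not. Fallback with known chemistry, annulating ring A onto a preformed ring B, setting out from chloride 9: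
   - Magnesium in THF converts 9 into [2-(methoxymethoxy)benzyl]magnesium chloride F1.
   - CuBr·SMe2-catalysed conjugate addition of F1 to the known building block (4S)-4-[(tert-butyldimethylsilyl)oxy]cyclohex-2-en-1-one F2 occurs anti to the silyloxy group and gives the chloromagnesium enolate F3.
   - Methylation in the same flask (MeI, HMPA) gives (2S,3S,4S)-4-[(tert-butyldimethylsilyl)oxy]-3-[2-(methoxymethoxy)benzyl]-2-methylcyclohexan-1-one F4.
   - Robinson annulation with ethyl vinyl ketone (KOH, MeOH) proceeds by Michael addition at the more substituted α-carbon anti to the neighbouring arylmethyl group, then aldol condensation. It gives the (8S,9S,10S) octalone silyl ether F5 with the C10 methyl cis to the C9 arylmethyl group.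
   - TBAF gives the alcohol F6, and Dess–Martin oxidation gives the (9S,10S) enedione F7.
   - Wittig methylenation of the saturated C8 carbonyl with methylidenetriphenylphosphorane F8 (from Ph3PCH3Br and KOtBu; the enone is masked as its dienolate) gives enone 20.
   - The route resumes at 20 and the copper hydride step is no longer needed.

2. Step 19. Alkylation of the hindered, fully substituted enolate by an unactivated iodide may be outrun by proton transfer between enolate and product, or by base-induced elimination in the side chain. Fallback, setting out from enone 20: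
   - The same lithium–ammonia reduction is quenched with TMSCl/Et3N, and the trimethylsilyl enol ether F9 is isolated.
   - Alcohol 26 is converted with Tf2O/2,6-lutidine into (3R)-3-bromo-4-chloro-4-methylpentyl trifluoromethanesulfonate F10.
   - MeLi in THF cleaves F9 to the alkoxide-free lithium enolate 28, which is alkylated at −78 °C by the far more reactive F10.
   - The route resumes at ketone 29.

3. Step 23. Hydrogen-atom transfer to the hindered bromoalkene may stall, or hydrogen may be delivered to the wrong face of the C3 radical and give the axial bromide. Fallback through a geminal dibromide, setting out from hydrazone 30: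
   - Oxidation with CuBr2/Et3N in MeOH gives the 3,3-dibromide F11.
   - (Me3Si)3SiH (1 equiv) with Et3B/air at low temperature removes one bromine; the α-bromo radical should take hydrogen on the face away from the two axial methyl groups and give the equatorial (3R) bromide F12 with the exocyclic alkene still in place.
   - Lemieux–Johnson cleavage of F12 (OsO4 cat., NaIO4) gives ketone 34, where the route resumes.

**Further compounds**
F1 | step 12 | [2-(methoxymethoxy)benzyl]magnesium chloride | Cl[Mg]Cc1ccccc1OCOC
F2 | step 12 | (4S)-4-[(tert-butyldimethylsilyl)oxy]cyclohex-2-en-1-one | O=C1C=C[C@@H](O[Si](C)(C)C(C)(C)C)CC1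
F3 | step 12 | chloromagnesium (3S,4S)-4-[(tert-butyldimethylsilyl)oxy]-3-[2-(methoxymethoxy)benzyl]cyclohex-1-en-1-olate | Cl[Mg]OC1=C[C@H](Cc2ccccc2OCOC)[C@@H](O[Si](C)(C)C(C)(C)C)CC1
F4 | step 12 | (2S,3S,4S)-4-[(tert-butyldimethylsilyl)oxy]-3-[2-(methoxymethoxy)benzyl]-2-methylcyclohexan-1-one | O=C1CC[C@H](O[Si](C)(C)C(C)(C)C)[C@@H](Cc2ccccc2OCOC)[C@@H]1C
F5 | step 12 | (8S,9S,10S)-8-[(tert-butyldimethylsilyl)oxy]-9-[2-(methoxymethoxy)benzyl]-4,10-dimethyl-octal-4-en-3-one | CC(C)(C)[Si](C)(C)O[C@H]1CCC2=C(C)C(=O)CC[C@@]2(C)[C@@H]1Cc1ccccc1OCOC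
F6 | step 12 | (8S,9S,10S)-8-hydroxy-9-[2-(methoxymethoxy)benzyl]-4,10-dimethyl-octal-4-en-3-one | O[C@H]1CCC2=C(C)C(=O)CC[C@@]2(C)[C@@H]1Cc1ccccc1OCOC
F7 | step 12 | (9S,10S)-9-[2-(methoxymethoxy)benzyl]-4,10-dimethyl-octal-4-ene-3,8-dione | O=C1CCC2=C(C)C(=O)CC[C@@]2(C)[C@@H]1Cc1ccccc1OCOC
F8 | step 12 | methylidenetriphenylphosphorane | C=P(c1ccccc1)(c1ccccc1)c1ccccc1
F9 | step 19 | trimethylsilyl enol ether of the (5S,9R,10S) trans-fused ketone (C3–C4 enol) | C=C1CC[C@@H]2C(C)=C(O[Si](C)(C)C)CC[C@@]2(C)[C@@H]1Cc1ccccc1OCOC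
F10 | step 19 | (3R)-3-bromo-4-chloro-4-methylpentyl trifluoromethanesulfonate | O=S(=O)(OCC[C@@H](Br)C(C)(C)Cl)C(F)(F)F
F11 | step 23 | (4R,5S,9R,10S)-3,3-dibromo-4-[(3R)-3-bromo-4-chloro-4-methylpentyl]-9-[2-(methoxymethoxy)benzyl]-4,10-dimethyl-8-methylidene-trans-decalin | C=C1CC[C@@H]2[C@@](C)(CC[C@@H](Br)C(C)(C)Cl)C(Br)(Br)CC[C@@]2(C)[C@@H]1Cc1ccccc1OCOC
F12 | step 23 | (3R,4R,5S,9R,10S)-3-bromo-4-[(3R)-3-bromo-4-chloro-4-methylpentyl]-9-[2-(methoxymethoxy)benzyl]-4,10-dimethyl-8-methylidene-trans-decalin | C=C1CC[C@@H]2[C@@](C)(CC[C@@H](Br)C(C)(C)Cl)[C@H](Br)CC[C@@]2(C)[C@@H]1Cc1ccccc1OCOC
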